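**Plan**
1. Cuts, in retrosynthetic order: the PMB-masked CO2H; O4–tigloyl; C3–O (ester introduced by SN2 inversion); C3–O and C4–O together, back to a C3=C4 alkene. O5 is then reconnected to C2, and the ring bonds C1–C2 and C5–C6 are cut by retro-[4+2] to furan and an acryloyl imide.
2. Enabling feature: in the cyclohexene ring C1–C6, the oxygen on C5 lies 1,4 across the ring from C2, and C2 is the β-carbon of the C1 carboxyl. A temporary O5–C2 bond therefore turns the ring into a 7-oxanorbornene (a furan adduct), and E1cB cleavage of that bond later creates C1=C2.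
3. Forward: the only carbocycle is closed first, as the oxa-bridged bicycle. The imide is exchanged for a PMB ester, the bridge is opened with O5 trapped as the acetate, C3=C4 is dihydroxylated, O3 and O4 are esterified in turn, and the acid is released last.
4. Stereochemistry: C5 is set by a Cu(II)–bis(oxazoline) catalyst. C4 and C3 are relayed from C5 in one event (OsO4 anti to the C5 acetoxy group). C3 is then inverted by the Mitsunobu reaction that installs its ester, giving the all-trans (3R,4R,5S) array, a 3-epi-ent-shikimate.
5. The three hydroxyls never compete: O5 is acetylated while it is the only oxygen function, O3 arrives already acylated, and O4 is the last free OH.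

Key step: step 1

Remark: 2, 8, 10 and 2,2'-isopropylidenebis[(4S)-4-tert-butyl-2-oxazoline] are taken as commercial. Ring atoms are numbered as in shikimic acid (C1 carboxyl, C3 6-methylheptanoate, C4 tiglate, C5 acetate, C6 CH2). In bicycles 3 and 4, C1/C2/C3/C4/C5/C6/O7 are the future C2/C1/C6/C5/C4/C3/O5.

Step 1
Reactants: 1 furan; 2 3-acryloyl-1,3-oxazolidin-2-one
Product: 3 3-[(1S,2S,4S)-7-oxabicyclo[2.2.1]hept-5-ene-2-carbonyl]-1,3-oxazolidin-2-one (endo adduct)
Conditions: [Cu((S,S)-t-Bu-box)](SbF6)2 (5 mol %), furan (excess), CH2Cl2, −78 °C; cold filtration through SiO2; recrystallisation (removes the exo isomer)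
Reagents that add atoms: none
Why: Imide 2 chelates the square-planar Cu(II)–bis(oxazoline) cation in its s-cis form, and this LUMO lowering lets the aromatic, reluctant diene furan add at −78 °C in a concerted suprafacial [4π+2π] cycloaddition that forms C1–C2 and C5–C6 (shikimate numbering) in one event; the closest known reaction type is the catalytic enantioselective Diels–Alder reaction of furan with an acryloyl imide. The cyclohexene ring is closed by intermolecular cycloaddition, and because the diene termini are already joined through the furan oxygen, the same two bonds also close the oxolane ring O7–C1–C2–C3–C4 of the bicycle, which is the temporary O5–C2 bridge. The two bridgehead centres are cis by the suprafacial addition to planar furan; their absolute sense (4S, the future C5) is set by a tert-butyl group of the (S,S)-ligand that shields the Cα-Si face, so furan should add to the Cα-Re face, and C2 (2S) follows from the kinetic endo transition state. Regioselectivity is not an issue because furan is symmetric. The step needs kinetic control, since the adduct should revert on warming while the Lewis acid is present, so the catalyst is removed cold. The minor exo adduct arises from the same dienophile face and carries the opposite bridgehead configuration, so it must be crystallised out because C2 is erased in step 3 and exo material would lower the enantiopurity of 6.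

Step 2
Reactants: 3 endo imide adduct
Product: 4 4-methoxybenzyl (1S,2S,4S)-7-oxabicyclo[2.2.1]hept-5-ene-2-carboxylate
Conditions: 4-MeOC6H4CH2OH, n-BuLi, THF, −78 → −20 °C; AcOH quench
Reagents that add atoms: 4-methoxybenzyl alcohol COc1ccc(CO)cc1
Why: Alcoholysis of an N-acyloxazolidinone with a lithium benzylic alkoxide (acyl transfer at the more electrophilic exocyclic carbonyl) removes the chelating helper and installs an acid-labile ester; the low temperature holds back β-elimination, no stereocentre is formed, and any epimerisation at C2 is harmless because that centre is erased in step 3.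

Step 3
Reactants: 4 PMB oxanorbornene ester
Product: 6 4-methoxybenzyl (5S)-5-acetoxycyclohexa-1,3-diene-1-carboxylate, via lithium alkoxide 5 (not isolated)
Conditions: LiHMDS (1.1 equiv), THF, −78 °C; then Ac2O, −78 → 0 °C
Reagents that add atoms: acetic anhydride CC(=O)OC(C)=O; lithium hexamethyldisilazide [Li+].C[Si](C)(C)[N-][Si](C)(C)C (lithium, in 5 only)
Why: Ester enolisation triggers E1cB (retro-oxa-Michael) cleavage of the temporary O5–C2 bond, driven by strain release and dienoate conjugation, which creates C1=C2 and frees O5 as alkoxide 5 for acetylation in the same flask; the C5–O bond is never broken, so 5S is retained.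

Step 4
Reactants: 6 dienyl acetate
Product: 7 4-methoxybenzyl (3S,4S,5S)-5-acetoxy-3,4-dihydroxycyclohex-1-ene-1-carboxylate (3,4-cis, 4,5-trans; ent-shikimate configuration)
Conditions: OsO4 (cat.), NMO, citric acid, acetone/t-BuOH/H2O, 0 °C → rt
Reagents that add atoms: osmium tetroxide O=[Os](=O)(=O)=O (catalytic oxygen carrier); N-methylmorpholine N-oxide C[N+]1([O-])CCOCC1; water O
Why: Catalytic syn-dihydroxylation should pick the more electron-rich γ,δ-alkene C3=C4 of the dienoate and add to the face anti to the allylic C5 acetoxy group, setting C3 and C4 together from C5, while the citric acid buffer keeps the medium acidic enough to suppress an O5→O4 acetyl shift.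

Step 5
Reactants: 7 cis-diol; 8 6-methylheptanoic acid
Product: 9 4-methoxybenzyl (3R,4R,5S)-5-acetoxy-4-hydroxy-3-(6-methylheptanoyloxy)cyclohex-1-ene-1-carboxylate (all-trans)
Conditions: PPh3, DIAD (1.1 equiv each), THF, 0 °C → rt
Reagents that add atoms: none
Why: In this Mitsunobu reaction the two possible oxyphosphonium ions of the cis-diol should equilibrate through the dioxaphospholane, and only the allylic pseudoaxial C3–O group is displaced at a useful rate by the carboxylate (SN2, inversion to 3R), because C4 is flanked on both sides, SN2' attack at the ester-bearing C1 is electronically mismatched, and the cis C4-OH cannot close an epoxide.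

Step 6
Reactants: 9 C4 alcohol; 10 tigloyl chloride [(E)-2-methylbut-2-enoyl chloride]
Product: 11 4-methoxybenzyl (3R,4R,5S)-5-acetoxy-3-(6-methylheptanoyloxy)-4-[(E)-2-methylbut-2-enoyloxy]cyclohex-1-ene-1-carboxylate
Conditions: pyridine, DMAP (cat.), CH2Cl2, 0 °C → rt
Reagents that add atoms: none
Why: DMAP-catalysed acylation of the only free hydroxyl touches no stereocentre, and using pyridine instead of a trialkylamine avoids vinylketene formation from 10, so the conjugated (E)-enoate is kept.

Step 7
Reactants: 11 PMB triester
Product: 12 (3R,4R,5S)-5-acetoxy-3-(6-methylheptanoyloxy)-4-[(E)-2-methylbut-2-enoyloxy]cyclohex-1-ene-1-carboxylic acid (target)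
Conditions: TFA, anisole, CH2Cl2, 0 °C
Reagents that add atoms: none
Why: Acidolysis of the 4-methoxybenzyl ester (SN1 loss of the stabilised benzylic cation, trapped by anisole in a Friedel–Crafts alkylation) frees the acid without base, so the three esters are neither hydrolysed, shifted nor eliminated, and the allylic C3–O bond should not ionise because its cation would be conjugated with the electron-poor enoate.

**Compound list**
1 | furan | c1ccoc1 | starting material
2 | 3-acryloyl-1,3-oxazolidin-2-one | C=CC(=O)N1CCOC1=O | starting material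
3 | 3-[(1S,2S,4S)-7-oxabicyclo[2.2.1]hept-5-ene-2-carbonyl]-1,3-oxazolidin-2-one (endo) | O=C(N1CCOC1=O)[C@H]2C[C@H]3C=C[C@@H]2O3 | intermediate
4 | 4-methoxybenzyl (1S,2S,4S)-7-oxabicyclo[2.2.1]hept-5-ene-2-carboxylate | COc1ccc(COC(=O)[C@H]2C[C@H]3C=C[C@@H]2O3)cc1 | intermediate
5 | lithium alkoxide of 4-methoxybenzyl (5S)-5-hydroxycyclohexa-1,3-diene-1-carboxylate | [Li+].[O-][C@H]1CC(C(=O)OCc2ccc(OC)cc2)=CC=C1 | intermediate
6 | 4-methoxybenzyl (5S)-5-acetoxycyclohexa-1,3-diene-1-carboxylate | CC(=O)O[C@H]1CC(C(=O)OCc2ccc(OC)cc2)=CC=C1 | intermediate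
7 | 4-methoxybenzyl (3S,4S,5S)-5-acetoxy-3,4-dihydroxycyclohex-1-ene-1-carboxylate | O[C@@H]1[C@@H](OC(C)=O)CC(C(=O)OCc2ccc(OC)cc2)=C[C@@H]1O | intermediate
8 | 6-methylheptanoic acid | CC(C)CCCCC(=O)O | starting material
9 | 4-methoxybenzyl (3R,4R,5S)-5-acetoxy-4-hydroxy-3-(6-methylheptanoyloxy)cyclohex-1-ene-1-carboxylate | O[C@@H]1[C@@H](OC(C)=O)CC(C(=O)OCc2ccc(OC)cc2)=C[C@H]1OC(=O)CCCCC(C)C | intermediate
10 | tigloyl chloride, (E)-2-methylbut-2-enoyl chloride | C/C=C(\C)C(=O)Cl | starting material
11 | 4-methoxybenzyl (3R,4R,5S)-5-acetoxy-3-(6-methylheptanoyloxy)-4-[(E)-2-methylbut-2-enoyloxy]cyclohex-1-ene-1-carboxylate | C/C=C(\C)C(=O)O[C@@H]1[C@@H](OC(C)=O)CC(C(=O)OCc2ccc(OC)cc2)=C[C@H]1OC(=O)CCCCC(C)C | intermediate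
12 | (3R,4R,5S)-5-acetoxy-3-(6-methylheptanoyloxy)-4-[(E)-2-methylbut-2-enoyloxy]cyclohex-1-ene-1-carboxylic acid | C/C=C(\C)C(=O)O[C@@H]1[C@@H](OC(C)=O)CC(C(=O)O)=C[C@H]1OC(=O)CCCCC(C)C | target

Total step count: 7. Longest linear sequence: 7 (from 1 and 2).

**Steps most likely to fail**

Step 5. Three things may go wrong. The phosphonium may end up productively on O4, followed by participation of the neighbouring acetate. The C3 oxyphosphonium may eliminate toward an aromatic ring. The weakly acidic aliphatic acid may react sluggishly.
The fallback sets out from 7 and returns at 9. The cis-diol is tied up with SOCl2/Et3N (CH2Cl2, 0 °C) as the 3,4-cyclic sulfite F1. Caesium 6-methylheptanoate (8, Cs2CO3, DMF) then opens it by SN2 at the allylic C3 with inversion, the mode known for azide on shikimate 3,4-cyclic sulfites. This gives the C4 hydrogen sulfite F2 (caesium salt in the flask), which is hydrolysed on dilute acid work-up to 9. The leaving group is fixed on both oxygens and only its allylic end can be displaced, so the regiochemistry no longer depends on which hydroxyl is activated.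

Step 4. The small acetate may give too little facial bias. The acetyl group may drift from O5 to the new O4-H. Diene 6 may lose acetic acid and aromatise before it is oxidised.
The fallback sets out from 4 (through 5) and returns at 11. O5 is carried as a bulky silyl ether and acetylated last.
- Alkoxide 5 is trapped with TBSOTf instead of Ac2O to give the silyl ether F3.
- OsO4/NMO should add anti to the silyloxy group to give the diol F4.
- The Mitsunobu reaction with 8 gives the C3 ester F5.
- Acylation with 10 (pyridine, DMAP) gives the diester F6.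
- HF·pyridine (THF, 0 °C, acidic so that acyl shifts are suppressed) gives the C5 alcohol F7.
- Ac2O/pyridine gives 11.

Step 2. The alkoxide may act as a base and open the bridge at the imide stage, or it may attack the ring carbonyl of the oxazolidinone.
The fallback sets out from 3 and returns at 4. LiOH/H2O2 (THF/H2O, 0 °C), a weakly basic and strongly nucleophilic reagent, cleaves the imide to the carboxylic acid F8. Its caesium salt is O-alkylated with 4-methoxybenzyl chloride (Cs2CO3, DMF, rt) to 4. The ester bond is thus made at oxygen rather than at the acyl carbon, and the carboxylate has no readily removed α-proton, so the bridge stays closed.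

**Further compounds**
F1 | step 5 | 3,4-O-sulfinyl (cyclic sulfite) derivative of 7, epimers at sulfur | O=S1O[C@H]2C=C(C(=O)OCc3ccc(OC)cc3)C[C@H](OC(C)=O)[C@H]2O1
F2 | step 5 | C4 hydrogen sulfite of 9 | OS(=O)O[C@@H]1[C@@H](OC(C)=O)CC(C(=O)OCc2ccc(OC)cc2)=C[C@H]1OC(=O)CCCCC(C)C
F3 | step 4 | 4-methoxybenzyl (5S)-5-(tert-butyldimethylsilyloxy)cyclohexa-1,3-diene-1-carboxylate | CC(C)(C)[Si](C)(C)O[C@H]1CC(C(=O)OCc2ccc(OC)cc2)=CC=C1
F4 | step 4 | 4-methoxybenzyl (3S,4S,5S)-5-(tert-butyldimethylsilyloxy)-3,4-dihydroxycyclohex-1-ene-1-carboxylate | O[C@@H]1[C@@H](O[Si](C)(C)C(C)(C)C)CC(C(=O)OCc2ccc(OC)cc2)=C[C@@H]1O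
F5 | step 4 | 4-methoxybenzyl (3R,4S,5S)-5-(tert-butyldimethylsilyloxy)-4-hydroxy-3-(6-methylheptanoyloxy)cyclohex-1-ene-1-carboxylate | O[C@@H]1[C@@H](O[Si](C)(C)C(C)(C)C)CC(C(=O)OCc2ccc(OC)cc2)=C[C@H]1OC(=O)CCCCC(C)C
F6 | step 4 | 4-methoxybenzyl (3R,4S,5S)-5-(tert-butyldimethylsilyloxy)-3-(6-methylheptanoyloxy)-4-[(E)-2-methylbut-2-enoyloxy]cyclohex-1-ene-1-carboxylate | C/C=C(\C)C(=O)O[C@@H]1[C@@H](O[Si](C)(C)C(C)(C)C)CC(C(=O)OCc2ccc(OC)cc2)=C[C@H]1OC(=O)CCCCC(C)C
F7 | step 4 | 4-methoxybenzyl (3R,4R,5S)-5-hydroxy-3-(6-methylheptanoyloxy)-4-[(E)-2-methylbut-2-enoyloxy]cyclohex-1-ene-1-carboxylate | C/C=C(\C)C(=O)O[C@@H]1[C@@H](O)CC(C(=O)OCc2ccc(OC)cc2)=C[C@H]1OC(=O)CCCCC(C)C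
F8 | step 2 | (1S,2S,4S)-7-oxabicyclo[2.2.1]hept-5-ene-2-carboxylic acid (endo) | O=C(O)[C@H]1C[C@H]2C=C[C@@H]1O2
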